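The data were generated by integration from invented constants, noise included.

The dusk run, charged with 3.00 times the starting material of the winter run at the same reagent, had made 2.76 times as much target by the first reading, and I took that as a first sign that the rate is a constant times the starting material times the reagent.

common to all: free catalyst 0.0500 M
- winter: starting material 1.00 M; reagent 2.50 M
- autumn: starting material 0.400 M; reagent 1.90 M
- dusk: starting material 3.00 M; reagent 2.50 M
- spring: starting material 0.330 M; reagent 7.50 M; time 20 h

| run | time / h | [target] / M |
|---|---|---|
| winter run | 3.3 | 0.170 |
| winter run | 6.7 | 0.285 |
| winter run | 10 | 0.395 |
| winter run | 13 | 0.477 |
| winter run | 17 | 0.564 |
| winter run | 20 | 0.606 |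
| autumn run | 3.3 | 0.042 |
| autumn run | 6.7 | 0.095 |
| autumn run | 10 | 0.147 |
| autumn run | 13 | 0.153 |
| autumn run | 17 | 0.189 |
| autumn run | 20 | 0.204 |
| dusk run | 3.3 | 0.469 |
| dusk run | 6.7 | 0.778 |
| dusk run | 10 | 1.018 |
| dusk run | 13 | 1.204 |
| dusk run | 17 | 1.369 |
| dusk run | 20 | 1.493 |

(readings scatter by 0.01 M)

- Overall: starting material + reagent -> target, with free catalyst as catalyst.
- Constant volume, constant temperature.
- "The second partner" is reagent.
- An order is taken over about fifteen percent of the charge, up and down.

- how the opening rate goes with [reagent] round the charge of the winter run: the exponent of the rate at two percent of starting material gone to target
- how the opening rate goes with [starting material] round the charge of the winter run: the exponent of the rate at two percent of starting material gone to target (one fixed amount of target, the same in the runs compared)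
- the autumn run starts with 0.600 M less of starting material and of reagent than the winter run, and with no target. Compared where both hold the same amount of starting material, once fifteen percent of what the autumn run was charged with has turned into target, is the autumn run faster, slower or alike (within a tenth)?
- target in the spring run at 20 h, as a share of the starting material charged

Integrating that law up to the last reading, I read a constant of 0.0218 /M/h from the winter run, 0.0221 /M/h from the dusk run and 0.0200 /M/h from the autumn run, each carrying the scatter of its readings. So I committed to order 1 in each partner, and, since the autumn and winter runs share an excess of reagent of 1.50 M, to alike rates at equal starting material.

In the spring run I expected the rate to open at 0.0539 M/h and to slow through two factors. The starting-material factor falls with conversion, but the reagent factor, with 22.7 times as much reagent as starting material charged, stays above 0.956, which makes the spring run nearly pseudo-first-order, its rate per unit of starting material easing from 0.163 /h to 0.156 /h. For the spring run at 20 h I reckoned 3.13 turnovers, the turnover count being the constant times the excess of reagent over starting material times the time. Under this rate law, the share of starting material left, divided by the share of reagent left, is the exponential of minus that count. Taking the reagent factor at its lowest, I reckoned 4.20% of the starting material left, and so 95.8% as target.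

The forecast gave order 1 in reagent, order 1 in starting material, alike for the comparison, and 95.5% for the spring run, lower than my figure, with the warning that “any saturation would lower it”.

The simulation gave orders of 1.0 and 1.0, alike rates, and 95.9% in the spring run, so the forecast stood, on these steps:

    2 free catalyst ⇌ catalyst dimer, settled at all times (4.510 /M)
    catalyst dimer + starting material + reagent → target + catalyst dimer (5.472 /M²/h)
    free catalyst + impurity → spent catalyst
    starting material + reagent → target (0.01102 /M/h)

The simple law thus covers two routes. With the uncatalysed passing of starting material and reagent into target taken away, the spring run falls from 95.9% to 79.8% target. Read through the same rule, the spring run without that route stands at 1.56 turnovers, about half of the 3.13 I counted.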